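The ring is cut at the C4–C5 bond of the six-membered dienone ring. The quaternary C4 and its neighbour C5 both carry oxygen, so with the methyl groups removed this pair is a tertiary α-ketol, the signature of a crossed benzoin. Under a chiral triazolium carbene the formyl carbon (future C5) of an open-chain keto aldehyde becomes an acyl anion equivalent and adds to the ketone (future C4), which forms the carbocycle, the C4–C5 bond and the C4 stereocentre in one operation. The precursor is a (7S)-8-aryl-7-methyl-6-oxooctanal whose C8 centre stems from an oxazolidinone alkylation and which already holds the future C1 oxygen as a silyl ether, so that no late C–H oxidation is required.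

Key step: step 7

Numbering used below: C1 is the ring carbonyl carbon, C2 the allyl-bearing carbon, C3 the adjacent CH, C4 the quaternary carbon, C5 the methoxy-bearing alkene carbon, C6 the remaining CH; C8 is the side-chain CH(CH3).

Assumption: both antipodes of the aminoindanol-derived triazolium salt of step 7 are on sale; the one that sends the acyl anion carbon to the Si face of the ketone is picked in a pilot run.

Assumption: (2R)-2-(2-bromoethyl)oxirane is bought as the single enantiomer (otherwise it is reached by hydrolytic kinetic resolution of the racemate); its carbinol centre is oxidised away in step 11 and only serves to keep every intermediate a single diastereomer.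

Step 1
Reactants: 1 (2R)-2-(2-bromoethyl)oxirane; 2 vinylmagnesium bromide
Product: 3 (3S)-1-bromohex-5-en-3-ol
Conditions: CH2=CHMgBr, CuI (10 mol %), THF, −40 → −20 °C; then aq NH4Cl
Reagents that add atoms: none
Why: Copper-catalysed Grignard opening of the epoxide at its unsubstituted carbon outruns coupling at the primary bromide at low temperature, so the carbinol carbon keeps its configuration (the descriptor changes from R to S only through the priority rules).

Step 2
Reactants: 3 (3S)-1-bromohex-5-en-3-ol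
Product: 4 tert-butyl{[(3S)-1-bromohex-5-en-3-yl]oxy}dimethylsilane
Conditions: TBSOTf, 2,6-lutidine, CH2Cl2, −78 → 0 °C
Reagents that add atoms: tert-butyldimethylsilyl trifluoromethanesulfonate, CC(C)(C)[Si](C)(C)OS(=O)(=O)C(F)(F)F
Why: Silylation of a secondary alcohol with a silyl triflate and a hindered pyridine is fast at low temperature and leaves the alkyl bromide and the alkene alone.

Step 3
Reactants: 5 (4R)-4-benzyl-3-propanoyl-1,3-oxazolidin-2-one; 6 4-(bromomethyl)-1,2-dimethoxybenzene
Product: 8 (4R)-4-benzyl-3-[(2S)-3-(3,4-dimethoxyphenyl)-2-methylpropanoyl]-1,3-oxazolidin-2-one, via sodium enolate 7 (not isolated)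
Conditions: NaN(SiMe3)2, THF, −78 °C; then 6, −78 → −40 °C
Reagents that add atoms: none
Why: Evans alkylation, in which the chelated sodium (Z)-enolate is benzylated on the face away from the benzyl group of the (R)-auxiliary and thereby sets the (S) methyl-bearing centre that becomes C8.

Step 4
Reactants: 8 (4R)-4-benzyl-3-[(2S)-3-(3,4-dimethoxyphenyl)-2-methylpropanoyl]-1,3-oxazolidin-2-one
Product: 9 (2S)-3-(3,4-dimethoxyphenyl)-N-methoxy-N,2-dimethylpropanamide
Conditions: MeNH(OMe)·HCl, AlMe3, CH2Cl2, 0 → 25 °C; then aq HCl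
Reagents that add atoms: N,O-dimethylhydroxylamine hydrochloride, CNOC.Cl
Why: The aluminium amide formed from AlMe3 and the hydroxylamine salt attacks the exocyclic acyl carbonyl of the imide (Weinreb transamidation) and frees the auxiliary without touching the α-stereocentre.

Step 5
Reactants: 9 (2S)-3-(3,4-dimethoxyphenyl)-N-methoxy-N,2-dimethylpropanamide; 4 tert-butyl{[(3S)-1-bromohex-5-en-3-yl]oxy}dimethylsilane
Product: 11 (2S,6R)-6-[(tert-butyldimethylsilyl)oxy]-1-(3,4-dimethoxyphenyl)-2-methylnon-8-en-3-one, via Grignard reagent 10 (not isolated)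
Conditions: 4, Mg, THF, 45 °C; then 9, THF, 0 °C; then aq NH4Cl
Reagents that add atoms: none
Why: Weinreb ketone synthesis, in which the Grignard reagent adds once to give a magnesium chelate that breaks down to the ketone only on quench, so over-addition and epimerisation next to the carbonyl are avoided.

Step 6
Reactants: 11 (2S,6R)-6-[(tert-butyldimethylsilyl)oxy]-1-(3,4-dimethoxyphenyl)-2-methylnon-8-en-3-one
Product: 13 (3R,7S)-3-[(tert-butyldimethylsilyl)oxy]-8-(3,4-dimethoxyphenyl)-7-methyl-6-oxooctanal, via diol 12 (not isolated)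
Conditions: OsO4 (2 mol %), NaIO4, 2,6-lutidine, 1,4-dioxane/H2O, 25 °C
Reagents that add atoms: osmium tetroxide, O=[Os](=O)(=O)=O; sodium periodate, [Na+].[O-]I(=O)(=O)=O
Why: Lemieux–Johnson oxidation (catalytic dihydroxylation, then periodate glycol cleavage, buffered by 2,6-lutidine) cuts only the terminal alkene and, unlike ozone, spares the electron-rich dimethoxyarene.

Step 7
Reactants: 13 (3R,7S)-3-[(tert-butyldimethylsilyl)oxy]-8-(3,4-dimethoxyphenyl)-7-methyl-6-oxooctanal
Product: 14 (2R,5R)-5-[(tert-butyldimethylsilyl)oxy]-2-[(2S)-1-(3,4-dimethoxyphenyl)propan-2-yl]-2-hydroxycyclohexan-1-one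
Conditions: 2-(pentafluorophenyl)-5a,10b-dihydro-4H,6H-indeno[2,1-b][1,2,4]triazolo[4,3-d][1,4]oxazin-2-ium tetrafluoroborate (Si-face-selective antipode, 15 mol %), Et3N (15 mol %), toluene (0.05 M), 25 °C
Reagents that add atoms: none
Why: The free carbene adds to the aldehyde carbon (C5) and a proton shift gives the enaminol (Breslow intermediate), whose nucleophilic C5 attacks the C4 ketone; proton transfer and loss of the carbene from the adduct then leave the α-ketol and restart the cycle. The closest known reaction type is the enantioselective intramolecular crossed aldehyde–ketone benzoin cyclisation under chiral triazolium carbene catalysis, which gives cyclic tertiary α-ketols. The ring closes in a 6-exo-trig mode, C5 adding to a carbonyl whose C=O bond lies outside the new ring. The C4 centre is controlled by the chiral carbene, which must present C5 to the Si face of the ketone to give the (2R) ketol; the open-chain Felkin–Anh preference of the (S)-configured C8 points to the same face, so a matched pair is expected, and the C1 silyl ether can lie equatorial in the chair-like transition state. The step needs chemoselectivity (aldehyde as donor, ketone as acceptor) and survival of the C8 and C1 centres: the carbene engages only the unhindered aldehyde, the chain length leaves a six-membered ring as the only strain-free closure, and catalytic triethylamine is too weak to enolise the α-branched ketone or to eliminate the silyloxy group, which sits β and not α to the acyl anion carbon and so cannot be expelled from the enaminol.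

Step 8
Reactants: 14 (2R,5R)-5-[(tert-butyldimethylsilyl)oxy]-2-[(2S)-1-(3,4-dimethoxyphenyl)propan-2-yl]-2-hydroxycyclohexan-1-one
Product: 15 (2R,5R)-5-[(tert-butyldimethylsilyl)oxy]-2-[(2S)-1-(3,4-dimethoxyphenyl)propan-2-yl]-2-methoxycyclohexan-1-one
Conditions: MeOTf, 2,6-di-tert-butyl-4-methylpyridine, CH2Cl2, 25 → 40 °C
Reagents that add atoms: methyl trifluoromethanesulfonate, COS(=O)(=O)C(F)(F)F
Why: O-Methylation of the hindered tertiary alcohol by the powerful electrophile methyl triflate, with a non-nucleophilic pyridine as acid scavenger, needs no strong base, so the ketone is not enolised and the α-ketol cannot rearrange.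

Step 9
Reactants: 15 (2R,5R)-5-[(tert-butyldimethylsilyl)oxy]-2-[(2S)-1-(3,4-dimethoxyphenyl)propan-2-yl]-2-methoxycyclohexan-1-one
Product: 17 tert-butyl({(1R,4R)-4-[(2S)-1-(3,4-dimethoxyphenyl)propan-2-yl]-3,4-dimethoxycyclohex-2-en-1-yl}oxy)dimethylsilane, via potassium enolate 16 (not isolated)
Conditions: KN(SiMe3)2, THF, −78 °C; then MeOTf, DMPU, −78 °C
Reagents that add atoms: methyl trifluoromethanesulfonate, COS(=O)(=O)C(F)(F)F
Why: Because C4 is quaternary the ketone can enolise only toward C6, and the dissociated potassium enolate is methylated on oxygen by the hard electrophile methyl triflate (enolate O-alkylation), the silyloxide at C1 being too poor a leaving group for β-elimination at −78 °C.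

Step 10
Reactants: 17 tert-butyl({(1R,4R)-4-[(2S)-1-(3,4-dimethoxyphenyl)propan-2-yl]-3,4-dimethoxycyclohex-2-en-1-yl}oxy)dimethylsilane
Product: 18 (1R,4R)-4-[(2S)-1-(3,4-dimethoxyphenyl)propan-2-yl]-3,4-dimethoxycyclohex-2-en-1-ol
Conditions: Bu4NF, THF, 0 °C
Reagents that add atoms: none
Why: Fluoride-induced desilylation removes the secondary silyl ether under non-acidic conditions, which keeps the acid-sensitive enol ether intact.

Step 11
Reactants: 18 (1R,4R)-4-[(2S)-1-(3,4-dimethoxyphenyl)propan-2-yl]-3,4-dimethoxycyclohex-2-en-1-ol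
Product: 19 (4R)-4-[(2S)-1-(3,4-dimethoxyphenyl)propan-2-yl]-3,4-dimethoxycyclohex-2-en-1-one
Conditions: MnO2, CH2Cl2, 25 °C
Reagents that add atoms: none
Why: Manganese dioxide oxidises the allylic alcohol selectively and under neutral conditions to the enone, here a vinylogous ester whose methoxy group is fixed at C5 by the order of events.

Step 12
Reactants: 19 (4R)-4-[(2S)-1-(3,4-dimethoxyphenyl)propan-2-yl]-3,4-dimethoxycyclohex-2-en-1-one; 20 allyl bromide (3-bromoprop-1-ene)
Product: 22 (4R)-4-[(2S)-1-(3,4-dimethoxyphenyl)propan-2-yl]-3,4-dimethoxy-6-(prop-2-en-1-yl)cyclohex-2-en-1-one (both C6 epimers), via lithium dienolate 21 (not isolated)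
Conditions: LiN(i-Pr)2, THF, −78 °C; then 20, DMPU, −78 → −30 °C
Reagents that add atoms: none
Why: Kinetic deprotonation of the vinylogous ester occurs at the α′ carbon C2 (the γ carbon C4 is quaternary) and the cross-conjugated enolate is C-allylated by the reactive allylic bromide in a Stork–Danheiser alkylation; the new C2 centre becomes sp2 in the next step, so its configuration does not matter.

Step 13
Reactants: 22 (4R)-4-[(2S)-1-(3,4-dimethoxyphenyl)propan-2-yl]-3,4-dimethoxy-6-(prop-2-en-1-yl)cyclohex-2-en-1-one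
Product: 26 (4S)-4-[(2S)-1-(3,4-dimethoxyphenyl)propan-2-yl]-4,5-dimethoxy-2-(prop-2-en-1-yl)cyclohexa-2,5-dien-1-one (target), via lithium enolate 23 (not isolated), via selenide 24 (not isolated), via selenoxide 25 (not isolated)
Conditions: LiN(i-Pr)2, THF, −78 °C; PhSeBr, −78 °C; then H2O2 (30 %), pyridine, 0 → 25 °C
Reagents that add atoms: none
Why: A second enolisation at C2 and selenenylation give the tertiary selenide, whose selenoxide undergoes syn-elimination (selenoxide elimination) with a ring hydrogen at C3 to give the endocyclic cross-conjugated dienone, while the quaternary C4 and the C8 centre are not touched.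

Compound list
1 | (2R)-2-(2-bromoethyl)oxirane | BrCC[C@@H]1CO1 | starting material
2 | vinylmagnesium bromide | C=C[Mg]Br | starting material
3 | (3S)-1-bromohex-5-en-3-ol | C=CC[C@H](O)CCBr | intermediate
4 | tert-butyl{[(3S)-1-bromohex-5-en-3-yl]oxy}dimethylsilane | C=CC[C@H](O[Si](C)(C)C(C)(C)C)CCBr | intermediate
5 | (4R)-4-benzyl-3-propanoyl-1,3-oxazolidin-2-one | CCC(=O)N1[C@H](Cc2ccccc2)COC1=O | starting material
6 | 4-(bromomethyl)-1,2-dimethoxybenzene | COc1ccc(CBr)cc1OC | starting material
7 | sodium (1Z)-1-[(4R)-4-benzyl-2-oxo-1,3-oxazolidin-3-yl]prop-1-en-1-olate | [Na+].[O-]/C(=C\C)N1[C@H](Cc2ccccc2)COC1=O | intermediate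
8 | (4R)-4-benzyl-3-[(2S)-3-(3,4-dimethoxyphenyl)-2-methylpropanoyl]-1,3-oxazolidin-2-one | C[C@@H](Cc1ccc(OC)c(OC)c1)C(=O)N1[C@H](Cc2ccccc2)COC1=O | intermediate
9 | (2S)-3-(3,4-dimethoxyphenyl)-N-methoxy-N,2-dimethylpropanamide | C[C@@H](Cc1ccc(OC)c(OC)c1)C(=O)N(C)OC | intermediate
10 | bromo{(3S)-3-[(tert-butyldimethylsilyl)oxy]hex-5-en-1-yl}magnesium | C=CC[C@H](O[Si](C)(C)C(C)(C)C)CC[Mg]Br | intermediate
11 | (2S,6R)-6-[(tert-butyldimethylsilyl)oxy]-1-(3,4-dimethoxyphenyl)-2-methylnon-8-en-3-one | C=CC[C@H](O[Si](C)(C)C(C)(C)C)CCC(=O)[C@@H](C)Cc1ccc(OC)c(OC)c1 | intermediate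
12 | (2S,6R)-6-[(tert-butyldimethylsilyl)oxy]-1-(3,4-dimethoxyphenyl)-8,9-dihydroxy-2-methylnonan-3-one (both C8 epimers) | OCC(O)C[C@H](O[Si](C)(C)C(C)(C)C)CCC(=O)[C@@H](C)Cc1ccc(OC)c(OC)c1 | intermediate
13 | (3R,7S)-3-[(tert-butyldimethylsilyl)oxy]-8-(3,4-dimethoxyphenyl)-7-methyl-6-oxooctanal | O=CC[C@H](O[Si](C)(C)C(C)(C)C)CCC(=O)[C@@H](C)Cc1ccc(OC)c(OC)c1 | intermediate
14 | (2R,5R)-5-[(tert-butyldimethylsilyl)oxy]-2-[(2S)-1-(3,4-dimethoxyphenyl)propan-2-yl]-2-hydroxycyclohexan-1-one | O=C1C[C@H](O[Si](C)(C)C(C)(C)C)CC[C@@]1(O)[C@@H](C)Cc1ccc(OC)c(OC)c1 | intermediate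
15 | (2R,5R)-5-[(tert-butyldimethylsilyl)oxy]-2-[(2S)-1-(3,4-dimethoxyphenyl)propan-2-yl]-2-methoxycyclohexan-1-one | O=C1C[C@H](O[Si](C)(C)C(C)(C)C)CC[C@@]1(OC)[C@@H](C)Cc1ccc(OC)c(OC)c1 | intermediate
16 | potassium (3R,6R)-3-[(tert-butyldimethylsilyl)oxy]-6-[(2S)-1-(3,4-dimethoxyphenyl)propan-2-yl]-6-methoxycyclohex-1-en-1-olate | [K+].[O-]C1=C[C@H](O[Si](C)(C)C(C)(C)C)CC[C@@]1(OC)[C@@H](C)Cc1ccc(OC)c(OC)c1 | intermediate
17 | tert-butyl({(1R,4R)-4-[(2S)-1-(3,4-dimethoxyphenyl)propan-2-yl]-3,4-dimethoxycyclohex-2-en-1-yl}oxy)dimethylsilane | COC1=C[C@H](O[Si](C)(C)C(C)(C)C)CC[C@@]1(OC)[C@@H](C)Cc1ccc(OC)c(OC)c1 | intermediate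
18 | (1R,4R)-4-[(2S)-1-(3,4-dimethoxyphenyl)propan-2-yl]-3,4-dimethoxycyclohex-2-en-1-ol | COC1=C[C@H](O)CC[C@@]1(OC)[C@@H](C)Cc1ccc(OC)c(OC)c1 | intermediate
19 | (4R)-4-[(2S)-1-(3,4-dimethoxyphenyl)propan-2-yl]-3,4-dimethoxycyclohex-2-en-1-one | COC1=CC(=O)CC[C@@]1(OC)[C@@H](C)Cc1ccc(OC)c(OC)c1 | intermediate
20 | allyl bromide (3-bromoprop-1-ene) | C=CCBr | starting material
21 | lithium (4R)-4-[(2S)-1-(3,4-dimethoxyphenyl)propan-2-yl]-4,5-dimethoxycyclohexa-1,5-dien-1-olate | [Li+].[O-]C1=CC[C@@](OC)([C@@H](C)Cc2ccc(OC)c(OC)c2)C(OC)=C1 | intermediate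
22 | (4R)-4-[(2S)-1-(3,4-dimethoxyphenyl)propan-2-yl]-3,4-dimethoxy-6-(prop-2-en-1-yl)cyclohex-2-en-1-one (both C6 epimers) | C=CCC1C[C@@](OC)([C@@H](C)Cc2ccc(OC)c(OC)c2)C(OC)=CC1=O | intermediate
23 | lithium (4R)-4-[(2S)-1-(3,4-dimethoxyphenyl)propan-2-yl]-4,5-dimethoxy-2-(prop-2-en-1-yl)cyclohexa-1,5-dien-1-olate | [Li+].[O-]C1=C(CC=C)C[C@@](OC)([C@@H](C)Cc2ccc(OC)c(OC)c2)C(OC)=C1 | intermediate
24 | (4R)-4-[(2S)-1-(3,4-dimethoxyphenyl)propan-2-yl]-3,4-dimethoxy-6-(phenylselanyl)-6-(prop-2-en-1-yl)cyclohex-2-en-1-one (both C6 epimers) | C=CCC1([Se]c2ccccc2)C[C@@](OC)([C@@H](C)Cc3ccc(OC)c(OC)c3)C(OC)=CC1=O | intermediate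
25 | (4R)-6-(benzeneseleninyl)-4-[(2S)-1-(3,4-dimethoxyphenyl)propan-2-yl]-3,4-dimethoxy-6-(prop-2-en-1-yl)cyclohex-2-en-1-one (mixture of isomers at C6 and selenium) | C=CCC1([Se](=O)c2ccccc2)C[C@@](OC)([C@@H](C)Cc3ccc(OC)c(OC)c3)C(OC)=CC1=O | intermediate
26 | (4S)-4-[(2S)-1-(3,4-dimethoxyphenyl)propan-2-yl]-4,5-dimethoxy-2-(prop-2-en-1-yl)cyclohexa-2,5-dien-1-one | C=CCC1=C[C@@](OC)([C@@H](C)Cc2ccc(OC)c(OC)c2)C(OC)=CC1=O | target

Total step count: 13.
Longest linear sequence: 11 steps (steps 3 to 13 from imide 5; equally steps 1, 2 and 5 to 13 from epoxide 1).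

Steps most likely to fail

Step 7 (ring closure). The acyl anion equivalent may add too slowly to the α-branched dialkyl ketone, so that aldol closure, aldehyde dimerisation or epimerisation at C8 takes over, or it may attack the wrong face of the ketone. Fallback: setting out from 13, the same C4–C5 bond would be made reductively by a ketyl–carbonyl (pinacol) cyclisation with SmI2 (THF, t-BuOH, −78 °C), which gives the cyclohexane-1,2-diol F1 under substrate control. After separation of the C4 diastereomers, oxidation of the secondary carbinol alone with IBX (DMSO, 25 °C) comes back to the route at 14.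

Step 13 (desaturation). The selenoxide may eliminate toward the allylic CH2 of the side chain and give an exocyclic diene, or PhSeBr may add to the terminal alkene. Fallback: setting out from 19, the position of the double bond would be fixed before the allyl group arrives. Hydroxylation of the lithium dienolate with 3-phenyl-2-(phenylsulfonyl)oxaziridine gives the α′-hydroxy ketone F2. Swern oxidation gives the 1,2-dione, which can enolise only toward C3 and so exists as the diosphenol F3. Tf2O/pyridine gives the enol triflate F4, and Stille coupling with allyltributylstannane (Pd(PPh3)4, LiCl, THF, 65 °C) comes back to the route at 26.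

Step 9 (enol ether). The potassium enolate may be methylated on carbon (C6) instead of oxygen, or may expel the C1 silyloxy group. Fallback: setting out from 15, no enolate would be used. Acetalisation with MeOSiMe3 and catalytic TMSOTf (CH2Cl2, −78 °C) gives the dimethyl ketal F5. Removal of one methanol with TMSOTf and i-Pr2NEt (0 °C), possible only toward C6, comes back to the route at 17.

Further compounds
F1 | step 7 | (1R,4R)-4-[(tert-butyldimethylsilyl)oxy]-1-[(2S)-1-(3,4-dimethoxyphenyl)propan-2-yl]cyclohexane-1,2-diol (both C2 epimers) | OC1C[C@H](O[Si](C)(C)C(C)(C)C)CC[C@@]1(O)[C@@H](C)Cc1ccc(OC)c(OC)c1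
F2 | step 13 | (4R)-4-[(2S)-1-(3,4-dimethoxyphenyl)propan-2-yl]-6-hydroxy-3,4-dimethoxycyclohex-2-en-1-one (both C6 epimers) | OC1C[C@@](OC)([C@@H](C)Cc2ccc(OC)c(OC)c2)C(OC)=CC1=O
F3 | step 13 | (4S)-4-[(2S)-1-(3,4-dimethoxyphenyl)propan-2-yl]-2-hydroxy-4,5-dimethoxycyclohexa-2,5-dien-1-one | OC1=C[C@@](OC)([C@@H](C)Cc2ccc(OC)c(OC)c2)C(OC)=CC1=O
F4 | step 13 | (3S)-3-[(2S)-1-(3,4-dimethoxyphenyl)propan-2-yl]-3,4-dimethoxy-6-oxocyclohexa-1,4-dien-1-yl trifluoromethanesulfonate | O=S(=O)(OC1=C[C@@](OC)([C@@H](C)Cc2ccc(OC)c(OC)c2)C(OC)=CC1=O)C(F)(F)F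
F5 | step 9 | tert-butyl({(1R,4R)-4-[(2S)-1-(3,4-dimethoxyphenyl)propan-2-yl]-3,3,4-trimethoxycyclohexyl}oxy)dimethylsilane | COC1(OC)C[C@H](O[Si](C)(C)C(C)(C)C)CC[C@@]1(OC)[C@@H](C)Cc1ccc(OC)c(OC)c1
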